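A four-day yield could not be read off the summer run, whose last reading stood at 10.0 h. In these flasks a single-handed free catalyst works on a racemate with a partner, and the quantity wanted is left-handed product at the end.

common to all: left-handed substrate 0.40 M; right-handed substrate 0.40 M
- summer: partner 3 equiv; free catalyst 3.8 mol%; temperature 50 °C; run made earlier
- Thursday's: partner 3.00 equiv; free catalyst 2.5 mol%; temperature 50 °C; time 4.0 d
- Sunday's: partner 3.00 equiv; free catalyst 2.5 mol%; temperature 30 °C; time 4.0 d
- Monday's: partner 3.00 equiv; free catalyst 2.5 mol%; temperature 70 °C; time 4.0 d
- Tuesday's: partner 3.00 equiv; free catalyst 2.5 mol%; temperature 10 °C; time 4.0 d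

summer run (percent of the left-handed substrate and right-handed substrate together charged)

| time / h | left-handed product / % | left-handed substrate / % |
|---|---|---|
| 0.833 | 0.3 | 48.2 |
| 2.50 | 2.6 | 46.9 |
| 4.00 | 3.7 | 46.0 |
| 6.00 | 4.4 | 44.4 |
| 10.0 | 7.7 | 41.6 |

(scatter of a reading: 0.3 percentage points)

- free catalyst is single-handed; left-handed substrate and right-handed substrate are mirror images of each other, charged as a racemate, each of them at the stated concentration
- what was read earlier has a scatter of 0.3 percentage points, one standard deviation
- the earlier runs do not show what temperature does; that part of a forecast is a guess
- no earlier run changes the charge of free catalyst; that part of a forecast is a guess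

- which flask leads in amount of left-handed product, in percent of the left-handed substrate and right-handed substrate together charged ("all alike" within 1.5 percentage points) (Thursday's / Sunday's / Monday's / Tuesday's / all alike)
- how much left-handed product is there at the end, in percent of the left-handed substrate and right-handed substrate together charged: Thursday's
- how much left-handed product is there at the end, in percent of the left-handed substrate and right-handed substrate together charged: Sunday's
- how much left-handed product is there at the end, in percent of the left-handed substrate and right-handed substrate together charged: Monday's
- how much left-handed product is there at the end, in percent of the left-handed substrate and right-handed substrate together charged: Tuesday's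

I first asked which inputs had to be good. The scatter, 0.3 percentage points on a last reading of 7.7%, was tolerable. The loading was a guess: if the rate follows the catalyst, going from 3.8 mol% to 2.5 mol% takes away a third. Temperature was unmeasured, so any figure at 10 °C or 70 °C was a guess too. The order of the rate mattered more. Left-handed substrate went from 48.2% to 41.6%, and partner was never read, so the run could not show which concentration the rate follows.

I therefore kept what the run does give: p = 0.203 /h, the catalyst pace, meaning percent of left-handed product per hour per mol% of free catalyst. For Thursday's flask, p gave my straight line of 48.6% at 4.0 d, with left-handed substrate 50.0% of the charge. That stretch is ten times the run's length, so I held the line as a ceiling.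

The forecast stood below it: 31% for Thursday's, 12% for Sunday's, 43% for Monday's and 3.5% for Tuesday's, with Monday's leading. Of the temperature it said, “Temperature is a guess”.

The flasks gave 17.3% on Thursday's, 13.1% on Sunday's, 6.48% on Monday's and 2.76% on Tuesday's, so Thursday's led.

    free catalyst + left-handed substrate ⇌ catalyst intermediate A (K = 2.52 /M, k = 95.5 /M/h, Ea = 47.0 kJ/mol, ΔH = −51.0 kJ/mol)
    free catalyst + right-handed substrate ⇌ catalyst intermediate B (K = 6.49 /M, k = 497 /M/h, Ea = 61.0 kJ/mol, ΔH = −13.0 kJ/mol)
    partner + catalyst intermediate A → free catalyst + left-handed product (k = 5.58 /M/h, Ea = 71.0 kJ/mol)
    partner + catalyst intermediate B → free catalyst + right-handed product (k = 2.50 /M/h, Ea = 80.0 kJ/mol)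
    free catalyst → spent catalyst A (k = 0.0569 /h, Ea = 106 kJ/mol)
    2 free catalyst → spent catalyst B (k = 20.0 /M/h, Ea = 73.0 kJ/mol)
    partner → decomposed reagent (k = 0.209 /h, Ea = 97.0 kJ/mol)
    (constants at 70 °C)

Dividing a yield by p and the loading gives working hours at the summer pace. Thursday's flask made 34.2 h of them in 4.0 d, with partner at 5.14%. The summer charge held equally long gives 23.0%, which is 29.8 h. The product step takes partner and catalyst intermediate A, first order in each. In Monday's flask partner, charged in excess at 3.00 equiv, stood at 0% at 4.00 d, with 1.09 M of decomposed reagent formed. Its decomposition, together with the back reaction of catalyst intermediate A, held Monday's left-handed product at 6.48%; without the back reaction that flask gives 23.5%, and without the decomposition 30.2%.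

(The numbers in the tables were computed on assumed constants; noise was put on by code.)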